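**Plan**

- Retrosynthesis: after removal of three silyl ethers, ring C is cut at C2–C3. The C3 carbinol next to the C4 aryl ketone of ring C is an α-ketol, the 1,2-shift isomer of a 3-hydroxy-2,3-dihydrobenzofuran-3-carbaldehyde in which C2 is still bonded to the future C4; this feature makes the key step possible.
- The benzofuranol is cut at C3–OH (enolate hydroxylation), at C2–C3 (carbenoid insertion into the benzylic C–H of an aryl benzyl ether), at the aryl–CH2CO2Me bond (Pd coupling of a zinc ester enolate) and at the benzylic C–O bond (Mitsunobu).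
- Ring A comes from 2-methylresorcinol (third oxygen by C–H borylation/oxidation, then one bromine); ring B from 4-hydroxybenzaldehyde and geranyl bromide.
- Forward: rings A and B are joined as an ether, the two-carbon ester is attached, the five-membered ring closes by C–H insertion, and after hydroxylation and adjustment to the aldehyde it is enlarged to ring C; desilylation ends the route.
- Stereochemistry: C2 is set by the chiral dirhodium carboxylate in the C–H insertion and carried through the shift with retention; C3 comes from the anti hydroxylation of step 11, relayed by the aluminium chelate of the 1,2-shift (2R,3R, trans).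

Key step: step 14

Abbreviations: TIPS = triisopropylsilyl; geranyl = (2E)-3,7-dimethylocta-2,6-dien-1-yl.

Assumption: with simple 2-(benzyloxy)phenyl diazoacetates the (S)-phthaloyl-tert-leucinate catalyst is taken to give the (2R,3S)-cis ester, so the (R)-ligand is specified for the (2S,3R) ester 16; if this crowded substrate responds in the opposite sense, Rh2(S-PTTL)4 is used with no other change.

**Route**

Step 1
Reactants: 1 2-methylresorcinol
Product: 2 2-methyl-1,3-bis(triisopropylsilyloxy)benzene
Conditions: TIPSCl (2.3 equiv), imidazole, DMF, rt to 40 °C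
Reagents that add atoms: chlorotriisopropylsilane, CC(C)[Si](Cl)(C(C)C)C(C)C
Why: Imidazole-promoted silylation of both phenols; TIPS ethers tolerate the later base, zinc and hydride reagents, carry no C–H bond at the five-ring distance from the later carbenoid, and their bulk steers the borylation of step 2.

Step 2
Reactants: 2 2-methyl-1,3-bis(triisopropylsilyloxy)benzene
Product: 4 4-methyl-3,5-bis(triisopropylsilyloxy)phenol, via arylboronic pinacol ester 3 (not isolated)
Conditions: [Ir(OMe)(cod)]2 (1.5 mol%), 4,4'-di-tert-butyl-2,2'-bipyridine (3 mol%), B2pin2 (1.0 equiv), THF, 80 °C; then Oxone (2KHSO5·KHSO4·K2SO4), acetone/H2O, 0 °C to rt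
Reagents that add atoms: potassium peroxymonosulfate, [K+].[O-]S(=O)(=O)OO
Why: Iridium-catalysed aromatic C–H borylation is sterically governed, so only the C–H flanked by two hydrogens (meta to both silyloxy groups) should react, and oxidation of the C–B bond in the same flask gives the phenol.

Step 3
Reactants: 4 4-methyl-3,5-bis(triisopropylsilyloxy)phenol
Product: 5 2-bromo-4-methyl-3,5-bis(triisopropylsilyloxy)phenol
Conditions: NBS (1.0 equiv), CH2Cl2, −78 to 0 °C
Reagents that add atoms: N-bromosuccinimide, O=C1CCC(=O)N1Br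
Why: Electrophilic aromatic bromination; the para position of the free phenol is blocked by methyl and its two ortho positions are equivalent by symmetry, so one equivalent of NBS at low temperature should give a single monobromide.

Step 4
Reactants: 6 4-hydroxybenzaldehyde; 7 geranyl bromide
Product: 8 3-geranyl-4-hydroxybenzaldehyde
Conditions: KOH (10% aq.), rt, slow addition of 7
Reagents that add atoms: none
Why: ortho-C-Alkylation of the phenoxide in water, where hydrogen bonding to oxygen favours attack through carbon; SN2 displacement at the primary allylic bromide keeps the E alkene, and the modest conversion expected is accepted on cheap materials (the O-geranyl ether is removed by chromatography).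

Step 5
Reactants: 8 3-geranyl-4-hydroxybenzaldehyde
Product: 9 3-geranyl-4-(triisopropylsilyloxy)benzaldehyde
Conditions: TIPSCl, imidazole, DMF, rt
Reagents that add atoms: chlorotriisopropylsilane, CC(C)[Si](Cl)(C(C)C)C(C)C
Why: Standard phenol silylation; the silyl ether later prevents quinone-methide opening at the benzylic carbon that becomes C2.

Step 6
Reactants: 9 3-geranyl-4-(triisopropylsilyloxy)benzaldehyde
Product: 10 [3-geranyl-4-(triisopropylsilyloxy)phenyl]methanol
Conditions: NaBH4, THF/MeOH, 0 °C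
Reagents that add atoms: none
Why: Borohydride reduction of an aryl aldehyde, which leaves the alkenes and the silyl ether untouched.

Step 7
Reactants: 5 2-bromo-4-methyl-3,5-bis(triisopropylsilyloxy)phenol; 10 [3-geranyl-4-(triisopropylsilyloxy)phenyl]methanol
Product: 11 2-bromo-1-{[3-geranyl-4-(triisopropylsilyloxy)phenyl]methoxy}-4-methyl-3,5-bis(triisopropylsilyloxy)benzene
Conditions: PPh3, DIAD, THF, 0 °C to rt
Reagents that add atoms: none
Why: Mitsunobu etherification of an acidic ortho-bromophenol with a primary benzylic alcohol; the neutral conditions avoid both a labile p-silyloxybenzyl halide and silyl transfer between phenoxides.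

Step 8
Reactants: 11 the aryl bromide of step 7; 12 methyl bromoacetate
Product: 14 methyl 2-[2-{[3-geranyl-4-(triisopropylsilyloxy)phenyl]methoxy}-5-methyl-4,6-bis(triisopropylsilyloxy)phenyl]acetate, via methyl (bromozincio)acetate 13 (not isolated)
Conditions: 12, Zn dust, TMSCl (cat.), THF, rt; then 11, Pd2(dba)3 (2.5 mol%), XPhos (10 mol%), THF, 65 °C
Reagents that add atoms: none
Why: Palladium-catalysed α-arylation of a zinc ester enolate (Reformatsky reagent, Negishi-type coupling); the nearly neutral zinc enolate spares the aryl silyl ethers, and a bulky dialkylbiarylphosphine is chosen for the doubly ortho-substituted, electron-rich bromide.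

Step 9
Reactants: 14 the aryl acetate of step 8
Product: 15 methyl 2-diazo-2-[2-{[3-geranyl-4-(triisopropylsilyloxy)phenyl]methoxy}-5-methyl-4,6-bis(triisopropylsilyloxy)phenyl]acetate
Conditions: 4-acetamidobenzenesulfonyl azide, DBU, dry MeCN, 0 °C to rt
Reagents that add atoms: 4-acetamidobenzenesulfonyl azide, CC(=O)Nc1ccc(cc1)S(=O)(=O)N=[N+]=[N-]
Why: Regitz diazo transfer to the benzylic ester position, the standard entry to aryl diazoacetates; dry conditions keep DBU from cleaving the aryl silyl ethers.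

Step 10
Reactants: 15 the aryl diazoacetate of step 9
Product: 16 methyl (2S,3R)-2-[3-geranyl-4-(triisopropylsilyloxy)phenyl]-5-methyl-4,6-bis(triisopropylsilyloxy)-2,3-dihydro-1-benzofuran-3-carboxylate (aryl and ester cis)
Conditions: Rh2(R-PTTL)4, dirhodium tetrakis[N-phthaloyl-(R)-tert-leucinate] (1–2 mol%), toluene, 4 Å sieves, −60 °C
Reagents that add atoms: none
Why: Intramolecular 1,5 C–H insertion of the donor/acceptor rhodium carbenoid into the benzylic, ether-activated C–H closes the five-membered ring; the chiral carboxylate ligands set C2 (the cis C3 centre formed with it is erased in step 11), and the silyl ethers offer no C–H at the five-ring distance.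

Step 11
Reactants: 16 the cis ester of step 10
Product: 18 methyl (2R,3S)-2-[3-geranyl-4-(triisopropylsilyloxy)phenyl]-3-hydroxy-5-methyl-4,6-bis(triisopropylsilyloxy)-2,3-dihydro-1-benzofuran-3-carboxylate (hydroxyl trans to aryl), via potassium ester enolate 17 (not isolated)
Conditions: KHMDS, THF, −78 °C; then 2-(phenylsulfonyl)-3-phenyloxaziridine, −78 °C; aq. NH4Cl
Reagents that add atoms: 2-(phenylsulfonyl)-3-phenyloxaziridine, O=S(=O)(N1OC1c1ccccc1)c1ccccc1
Why: Enolate hydroxylation with an N-sulfonyloxaziridine (Davis oxidation); the oxidant should approach the planar enolate from the face opposite the C2 aryl group, placing hydroxyl trans to aryl, and the low temperature together with the 5-endo geometry suppresses β-elimination of the ring oxygen, so C2 is kept.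

Step 12
Reactants: 18 the hydroxy ester of step 11
Product: 19 (2R,3R)-2-[3-geranyl-4-(triisopropylsilyloxy)phenyl]-3-(hydroxymethyl)-5-methyl-4,6-bis(triisopropylsilyloxy)-2,3-dihydro-1-benzofuran-3-ol
Conditions: LiBH4, THF, 0 °C to rt
Reagents that add atoms: none
Why: Borohydride reduction of an α-hydroxy ester to the 1,2-diol, mild enough for aryl silyl ethers and more dependable than a partial reduction stopped at the aldehyde.

Step 13
Reactants: 19 the diol of step 12
Product: 20 (2R,3S)-2-[3-geranyl-4-(triisopropylsilyloxy)phenyl]-3-hydroxy-5-methyl-4,6-bis(triisopropylsilyloxy)-2,3-dihydro-1-benzofuran-3-carbaldehyde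
Conditions: SO3·pyridine, DMSO, iPr2NEt, CH2Cl2, 0 °C; used without chromatography
Reagents that add atoms: none
Why: Parikh–Doering oxidation takes the primary alcohol to the aldehyde, cannot oxidise the tertiary hydroxyl, and does not cleave the glycol or touch the electron-rich arenes and alkenes.

Step 14
Reactants: 20 the hydroxy aldehyde of step 13
Product: 21 (2R,3R)-2-[3-geranyl-4-(triisopropylsilyloxy)phenyl]-3-hydroxy-6-methyl-5,7-bis(triisopropylsilyloxy)-2,3-dihydro-4H-chromen-4-one
Conditions: Al(OtBu)3 (2 equiv), toluene, rt to 60 °C, argon; aq. potassium sodium tartrate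
Reagents that add atoms: none
Why: Exchange of one tert-butoxide for the tertiary hydroxyl gives an aluminium alkoxide that also binds the formyl oxygen; in this five-membered chelate the alkoxide oxygen pushes while C2 shifts with its bonding pair from the carbinol carbon to the formyl carbon, so the old carbinol carbon becomes the C4 ketone and the formyl carbon the C3 carbinol. The closest known reaction type is the Lewis-acid α-ketol (acyloin) rearrangement with ring enlargement of 1-hydroxycycloalkanecarbaldehydes and the D-homo-annulation of 17-hydroxy-20-oxo steroids under aluminium alkoxides. Ring C is closed not by an end-to-end cyclisation but by one-carbon enlargement of the furan ring, the 1,2-shift inserting the formyl carbon between C2 and the former carbinol carbon. The new C3 centre is controlled by the carbinol configuration from step 11 and the syn-periplanar O–C–C=O geometry of the chelate, in which C2 can reach only the formyl face turned toward it; this should give 3R with hydroxyl trans to the aryl group, which is also the more stable diequatorial isomer, while C2 migrates with retention. The selectivity needed is migration of C2 and not of the ring A carbon: ring A that stays in place conjugates with the developing ketone, ring A is held coplanar with the furan ring and cannot reach the perpendicular bridging geometry of an aryl shift, and C2 is a benzylic, oxygen-bearing carbon of high migratory aptitude. Al(OtBu)3 has no transferable hydride, so the aldehyde is not reduced, and it is mild enough for the silyl ethers, the benzylic ether and the geranyl chain.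

Step 15
Reactants: 21 the tris-silyl flavanonol of step 14
Product: 22 (2R,3R)-2-(3-geranyl-4-hydroxyphenyl)-3,5,7-trihydroxy-6-methyl-2,3-dihydro-4H-chromen-4-one (target)
Conditions: TBAF (3.5 equiv), AcOH (4 equiv), THF, 0 °C
Reagents that add atoms: none
Why: Fluoride cleavage of the three aryl silyl ethers; acetic acid buffering keeps the freed phenoxides protonated, so that C2 is not epimerised through a quinone methide and the α-ketol is not isomerised.

**Compound list**

1 | 2-methylresorcinol | Cc1c(O)cccc1O | starting material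
2 | 2-methyl-1,3-bis(triisopropylsilyloxy)benzene | Cc1c(O[Si](C(C)C)(C(C)C)C(C)C)cccc1O[Si](C(C)C)(C(C)C)C(C)C | intermediate
3 | 4,4,5,5-tetramethyl-2-[4-methyl-3,5-bis(triisopropylsilyloxy)phenyl]-1,3,2-dioxaborolane (not isolated) | Cc1c(O[Si](C(C)C)(C(C)C)C(C)C)cc(B2OC(C)(C)C(C)(C)O2)cc1O[Si](C(C)C)(C(C)C)C(C)C | intermediate
4 | 4-methyl-3,5-bis(triisopropylsilyloxy)phenol | Cc1c(O[Si](C(C)C)(C(C)C)C(C)C)cc(O)cc1O[Si](C(C)C)(C(C)C)C(C)C | intermediate
5 | 2-bromo-4-methyl-3,5-bis(triisopropylsilyloxy)phenol | Cc1c(O[Si](C(C)C)(C(C)C)C(C)C)cc(O)c(Br)c1O[Si](C(C)C)(C(C)C)C(C)C | intermediate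
6 | 4-hydroxybenzaldehyde | O=Cc1ccc(O)cc1 | starting material
7 | geranyl bromide | CC(C)=CCC/C(C)=C/CBr | starting material
8 | 3-geranyl-4-hydroxybenzaldehyde | CC(C)=CCC/C(C)=C/Cc1cc(C=O)ccc1O | intermediate
9 | 3-geranyl-4-(triisopropylsilyloxy)benzaldehyde | CC(C)=CCC/C(C)=C/Cc1cc(C=O)ccc1O[Si](C(C)C)(C(C)C)C(C)C | intermediate
10 | [3-geranyl-4-(triisopropylsilyloxy)phenyl]methanol | CC(C)=CCC/C(C)=C/Cc1cc(CO)ccc1O[Si](C(C)C)(C(C)C)C(C)C | intermediate
11 | 2-bromo-1-{[3-geranyl-4-(triisopropylsilyloxy)phenyl]methoxy}-4-methyl-3,5-bis(triisopropylsilyloxy)benzene | CC(C)=CCC/C(C)=C/Cc1cc(COc2cc(O[Si](C(C)C)(C(C)C)C(C)C)c(C)c(O[Si](C(C)C)(C(C)C)C(C)C)c2Br)ccc1O[Si](C(C)C)(C(C)C)C(C)C | intermediate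
12 | methyl bromoacetate | COC(=O)CBr | starting material
13 | methyl (bromozincio)acetate (not isolated) | COC(=O)C[Zn]Br | intermediate
14 | methyl 2-[2-{[3-geranyl-4-(triisopropylsilyloxy)phenyl]methoxy}-5-methyl-4,6-bis(triisopropylsilyloxy)phenyl]acetate | CC(C)=CCC/C(C)=C/Cc1cc(COc2cc(O[Si](C(C)C)(C(C)C)C(C)C)c(C)c(O[Si](C(C)C)(C(C)C)C(C)C)c2CC(=O)OC)ccc1O[Si](C(C)C)(C(C)C)C(C)C | intermediate
15 | methyl 2-diazo-2-[2-{[3-geranyl-4-(triisopropylsilyloxy)phenyl]methoxy}-5-methyl-4,6-bis(triisopropylsilyloxy)phenyl]acetate | CC(C)=CCC/C(C)=C/Cc1cc(COc2cc(O[Si](C(C)C)(C(C)C)C(C)C)c(C)c(O[Si](C(C)C)(C(C)C)C(C)C)c2C(=[N+]=[N-])C(=O)OC)ccc1O[Si](C(C)C)(C(C)C)C(C)C | intermediate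
16 | methyl (2S,3R)-2-[3-geranyl-4-(triisopropylsilyloxy)phenyl]-5-methyl-4,6-bis(triisopropylsilyloxy)-2,3-dihydro-1-benzofuran-3-carboxylate | CC(C)=CCC/C(C)=C/Cc1cc([C@H]2Oc3cc(O[Si](C(C)C)(C(C)C)C(C)C)c(C)c(O[Si](C(C)C)(C(C)C)C(C)C)c3[C@H]2C(=O)OC)ccc1O[Si](C(C)C)(C(C)C)C(C)C | intermediate
17 | potassium ester enolate of 16 (not isolated) | CC(C)=CCC/C(C)=C/Cc1cc([C@H]2Oc3cc(O[Si](C(C)C)(C(C)C)C(C)C)c(C)c(O[Si](C(C)C)(C(C)C)C(C)C)c3C2=C([O-])OC)ccc1O[Si](C(C)C)(C(C)C)C(C)C.[K+] | intermediate
18 | methyl (2R,3S)-2-[3-geranyl-4-(triisopropylsilyloxy)phenyl]-3-hydroxy-5-methyl-4,6-bis(triisopropylsilyloxy)-2,3-dihydro-1-benzofuran-3-carboxylate | CC(C)=CCC/C(C)=C/Cc1cc([C@H]2Oc3cc(O[Si](C(C)C)(C(C)C)C(C)C)c(C)c(O[Si](C(C)C)(C(C)C)C(C)C)c3[C@@]2(O)C(=O)OC)ccc1O[Si](C(C)C)(C(C)C)C(C)C | intermediate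
19 | (2R,3R)-2-[3-geranyl-4-(triisopropylsilyloxy)phenyl]-3-(hydroxymethyl)-5-methyl-4,6-bis(triisopropylsilyloxy)-2,3-dihydro-1-benzofuran-3-ol | CC(C)=CCC/C(C)=C/Cc1cc([C@H]2Oc3cc(O[Si](C(C)C)(C(C)C)C(C)C)c(C)c(O[Si](C(C)C)(C(C)C)C(C)C)c3[C@@]2(O)CO)ccc1O[Si](C(C)C)(C(C)C)C(C)C | intermediate
20 | (2R,3S)-2-[3-geranyl-4-(triisopropylsilyloxy)phenyl]-3-hydroxy-5-methyl-4,6-bis(triisopropylsilyloxy)-2,3-dihydro-1-benzofuran-3-carbaldehyde | CC(C)=CCC/C(C)=C/Cc1cc([C@H]2Oc3cc(O[Si](C(C)C)(C(C)C)C(C)C)c(C)c(O[Si](C(C)C)(C(C)C)C(C)C)c3[C@@]2(O)C=O)ccc1O[Si](C(C)C)(C(C)C)C(C)C | intermediate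
21 | (2R,3R)-2-[3-geranyl-4-(triisopropylsilyloxy)phenyl]-3-hydroxy-6-methyl-5,7-bis(triisopropylsilyloxy)-2,3-dihydro-4H-chromen-4-one | CC(C)=CCC/C(C)=C/Cc1cc([C@H]2Oc3cc(O[Si](C(C)C)(C(C)C)C(C)C)c(C)c(O[Si](C(C)C)(C(C)C)C(C)C)c3C(=O)[C@@H]2O)ccc1O[Si](C(C)C)(C(C)C)C(C)C | intermediate
22 | (2R,3R)-2-(3-geranyl-4-hydroxyphenyl)-3,5,7-trihydroxy-6-methyl-2,3-dihydro-4H-chromen-4-one | CC(C)=CCC/C(C)=C/Cc1cc([C@H]2Oc3cc(O)c(C)c(O)c3C(=O)[C@@H]2O)ccc1O | target

**Totals**

Total step count: 15. Longest linear sequence: 12 steps (steps 1–3 and 7–15 from 2-methylresorcinol; equally steps 4–6 and 7–15 from 4-hydroxybenzaldehyde).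

**Steps most likely to fail**

Step 14. The ring A carbon may migrate in competition with C2, or the α-ketol may enolise on aluminium, which would erode C3 and, through ring opening, C2. The fallback makes the C2–C3 bond of ring C by a carbenoid C–H insertion at the six-membered stage and adds the C3 hydroxyl afterwards. It sets out from bromide 11. Bromine–lithium exchange (n-BuLi, THF, −78 °C) and acylation with N-methoxy-N-methylacetamide give the aryl methyl ketone F1. Detrifluoroacetylative diazo transfer (LiHMDS, CF3CO2CH2CF3, −78 °C; then methanesulfonyl azide, Et3N, MeCN) gives the α-diazo ketone F2. A chiral dirhodium tetracarboxylate (Rh2(S-PTTL)4 or its enantiomer, whichever gives 2S) inserts the carbenoid into the benzylic ether C–H with formation of the six-membered ring, giving the (2S)-flavanone F3. Its lithium enolate (LiHMDS, THF, −78 °C) is hydroxylated with 2-(phenylsulfonyl)-3-phenyloxaziridine anti to the 2-aryl group, which gives 21; the route is rejoined before step 15.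

Step 8. Oxidative addition and transmetalation may stall at the doubly ortho-substituted, electron-rich C–Br bond, so that protodebromination takes over. The fallback brings in the two-carbon unit as an electrophile and makes the diazo group from a ketone, not by diazo transfer. It sets out from 11. Bromine–lithium exchange (n-BuLi, THF, −78 °C) and inverse addition to dimethyl oxalate give the aryl glyoxylate F4. Condensation with p-toluenesulfonohydrazide (MeOH, cat. AcOH, 50 °C) gives the tosylhydrazone F5. DBU in CH2Cl2 at rt expels sulfinate (Bamford–Stevens) and gives the aryl diazoacetate 15; the route is rejoined at step 10.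

Step 10. Enantiofacial discrimination may be poor, because two ortho substituents twist the carbenoid out of the arene plane and the very electron-rich benzylic C–H may react by a stepwise hydride shift outside catalyst control. The fallback replaces asymmetric catalysis by resolution. It sets out from 15. Rh2(OAc)4 (CH2Cl2, rt) gives the dihydrobenzofuran ester as a mixture of stereoisomers F6. Hydroxylation as in step 11 converges the cis and trans isomers on the racemic hydroxy ester F7 (hydroxyl trans to aryl). Preparative chromatography on an amylose or cellulose carbamate chiral stationary phase gives the (2R,3S) enantiomer 18; the route is rejoined at step 12.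

**Further compounds**

F1 | step 14 | 1-[2-{[3-geranyl-4-(triisopropylsilyloxy)phenyl]methoxy}-5-methyl-4,6-bis(triisopropylsilyloxy)phenyl]ethan-1-one | CC(C)=CCC/C(C)=C/Cc1cc(COc2cc(O[Si](C(C)C)(C(C)C)C(C)C)c(C)c(O[Si](C(C)C)(C(C)C)C(C)C)c2C(C)=O)ccc1O[Si](C(C)C)(C(C)C)C(C)C
F2 | step 14 | 2-diazo-1-[2-{[3-geranyl-4-(triisopropylsilyloxy)phenyl]methoxy}-5-methyl-4,6-bis(triisopropylsilyloxy)phenyl]ethan-1-one | CC(C)=CCC/C(C)=C/Cc1cc(COc2cc(O[Si](C(C)C)(C(C)C)C(C)C)c(C)c(O[Si](C(C)C)(C(C)C)C(C)C)c2C(=O)C=[N+]=[N-])ccc1O[Si](C(C)C)(C(C)C)C(C)C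
F3 | step 14 | (2S)-2-[3-geranyl-4-(triisopropylsilyloxy)phenyl]-6-methyl-5,7-bis(triisopropylsilyloxy)-2,3-dihydro-4H-chromen-4-one | CC(C)=CCC/C(C)=C/Cc1cc([C@H]2Oc3cc(O[Si](C(C)C)(C(C)C)C(C)C)c(C)c(O[Si](C(C)C)(C(C)C)C(C)C)c3C(=O)C2)ccc1O[Si](C(C)C)(C(C)C)C(C)C
F4 | step 8 | methyl 2-[2-{[3-geranyl-4-(triisopropylsilyloxy)phenyl]methoxy}-5-methyl-4,6-bis(triisopropylsilyloxy)phenyl]-2-oxoacetate | CC(C)=CCC/C(C)=C/Cc1cc(COc2cc(O[Si](C(C)C)(C(C)C)C(C)C)c(C)c(O[Si](C(C)C)(C(C)C)C(C)C)c2C(=O)C(=O)OC)ccc1O[Si](C(C)C)(C(C)C)C(C)C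
F5 | step 8 | methyl 2-[2-{[3-geranyl-4-(triisopropylsilyloxy)phenyl]methoxy}-5-methyl-4,6-bis(triisopropylsilyloxy)phenyl]-2-[2-(4-methylbenzenesulfonyl)hydrazinylidene]acetate | CC(C)=CCC/C(C)=C/Cc1cc(COc2cc(O[Si](C(C)C)(C(C)C)C(C)C)c(C)c(O[Si](C(C)C)(C(C)C)C(C)C)c2C(=NNS(=O)(=O)c3ccc(C)cc3)C(=O)OC)ccc1O[Si](C(C)C)(C(C)C)C(C)C
F6 | step 10 | methyl 2-[3-geranyl-4-(triisopropylsilyloxy)phenyl]-5-methyl-4,6-bis(triisopropylsilyloxy)-2,3-dihydro-1-benzofuran-3-carboxylate, mixture of stereoisomers at C2 and C3 | CC(C)=CCC/C(C)=C/Cc1cc(C2Oc3cc(O[Si](C(C)C)(C(C)C)C(C)C)c(C)c(O[Si](C(C)C)(C(C)C)C(C)C)c3C2C(=O)OC)ccc1O[Si](C(C)C)(C(C)C)C(C)C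
F7 | step 10 | racemic methyl (2R*,3S*)-2-[3-geranyl-4-(triisopropylsilyloxy)phenyl]-3-hydroxy-5-methyl-4,6-bis(triisopropylsilyloxy)-2,3-dihydro-1-benzofuran-3-carboxylate (both enantiomers) | CC(C)=CCC/C(C)=C/Cc1cc([C@H]2Oc3cc(O[Si](C(C)C)(C(C)C)C(C)C)c(C)c(O[Si](C(C)C)(C(C)C)C(C)C)c3[C@@]2(O)C(=O)OC)ccc1O[Si](C(C)C)(C(C)C)C(C)C.CC(C)=CCC/C(C)=C/Cc1cc([C@@H]2Oc3cc(O[Si](C(C)C)(C(C)C)C(C)C)c(C)c(O[Si](C(C)C)(C(C)C)C(C)C)c3[C@]2(O)C(=O)OC)ccc1O[Si](C(C)C)(C(C)C)C(C)C
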